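**Retrosynthetic overview**

- The target is the monomethyl ether of a symmetric resorcinol. Central ring locants: C1 carries the 2-(3-methoxyphenyl)ethyl chain, C2/C4/C6 the 4-hydroxybenzyl groups, C3 the OH and C5 the OMe.
- The route rests on C5: it carries only oxygen and lies between C4 and C6, so it is brought in as carbon monoxide. C4–C3–C2–C1–C6 is a 3-acetoxy-1,4-enyne whose acetate moves from C2 to C3 while the C4–C5 and C5–C6 bonds form (rhodium carbonylative [5+1]).
- A plain benzyl-substituted internal alkyne would be expected to favour 1,3-acyloxy shift. The C4 benzyl carbon is therefore carried through the key step as a 4-(benzyloxy)benzoyl group (ynone), which polarises the alkyne for the 1,2-shift and is reduced back to CH2 at the end.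
- The enyne comes from acyl Sonogashira coupling of a tertiary propargyl acetate, made by ethynyl addition to an E-enone, itself from a Horner–Wadsworth–Emmons-derived Weinreb enamide and a benzyl Grignard reagent.
- Only the central benzene ring is formed (step 9); the four outer arene rings are bought. End game: O-methylation, LiAlH4, hydrogenolysis.

Key step: step 9

Remark on the chemistry: the target is achiral; the carbinol centres of 11, 12, 14 and 20 and the sp3 C6 of 17 are racemic and are all erased, and because the parent resorcinol is symmetric either central-ring oxygen may be the methylated one.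

**Route**

Step 1
Reactants: 1 diethyl {2-[methoxy(methyl)amino]-2-oxoethyl}phosphonate; 2 1-(2-bromoethyl)-3-methoxybenzene
Product: 3 diethyl {1-[methoxy(methyl)amino]-4-(3-methoxyphenyl)-1-oxobutan-2-yl}phosphonate (racemic)
Conditions: NaH, DMF, 0 °C; then 2, NaI (cat.), 50 °C
Reagents that add atoms: none
Why: SN2 C-alkylation of the stabilised phosphonate carbanion with a primary bromide (iodide catalysis), the phosphonate being kept in slight excess so that elimination to the styrene and double alkylation stay minor.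

Step 2
Reactants: 4 2-[4-(benzyloxy)phenyl]ethanol
Product: 5 [4-(benzyloxy)phenyl]acetaldehyde
Conditions: Dess–Martin periodinane, CH2Cl2, 0 °C to rt; used at once
Reagents that add atoms: none
Why: Dess–Martin oxidation stops cleanly at the aldehyde under near-neutral conditions, which suits a self-condensing arylacetaldehyde; the benzyl ether is inert.

Step 3
Reactants: 3 α-substituted Weinreb phosphonate; 5 [4-(benzyloxy)phenyl]acetaldehyde
Product: 6 (E)-4-[4-(benzyloxy)phenyl]-N-methoxy-2-[2-(3-methoxyphenyl)ethyl]-N-methylbut-2-enamide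
Conditions: NaH (0.95 equiv), THF, 0 °C; then 5, −40 to 0 °C
Reagents that add atoms: none
Why: Horner–Wadsworth–Emmons olefination with an α-alkyl phosphonoacetamide should give mainly the E alkene (amide carbonyl trans to the CH2Ar group) through reversible addition and syn elimination; with base as the limiting reagent only non-basic phosphate remains, which guards against double-bond migration.

Step 4
Reactants: 7 4-(benzyloxy)benzyl chloride
Product: 8 [4-(benzyloxy)benzyl]magnesium chloride (titrated THF solution)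
Conditions: Mg turnings (activated), THF, 0 °C, slow addition
Reagents that add atoms: magnesium, [Mg]
Why: Grignard formation by magnesium insertion into the benzylic C–Cl bond; dilution, low temperature and slow addition keep Wurtz coupling down, and the aryl benzyl ether does not react.

Step 5
Reactants: 6 (E)-Weinreb enamide; 8 [4-(benzyloxy)benzyl]magnesium chloride
Product: 9 (E)-1,5-bis[4-(benzyloxy)phenyl]-3-[2-(3-methoxyphenyl)ethyl]pent-3-en-2-one
Conditions: 8 (1.5 equiv), THF, −20 to 0 °C; cold aq. NH4Cl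
Reagents that add atoms: none
Why: Weinreb ketone synthesis, in which the magnesium-chelated tetrahedral adduct holds until the cold quench, so neither over-addition nor enolisation of the benzyl ketone can occur in the flask and the E alkene is untouched.

Step 6
Reactants: 9 (E)-enone; 10 ethynylmagnesium bromide
Product: 11 (E)-3-[4-(benzyloxy)benzyl]-6-[4-(benzyloxy)phenyl]-4-[2-(3-methoxyphenyl)ethyl]hex-4-en-1-yn-3-ol (racemic)
Conditions: LaCl3·2LiCl (1 equiv), THF, 0 °C; then 10 (2 equiv), 0 °C; aq. NH4Cl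
Reagents that add atoms: none
Why: 1,2-addition of a small alkynyl Grignard reagent to the ketone, with the lanthanum salt raising carbonyl electrophilicity and suppressing enolisation of the benzylic α-protons; the quaternary carbinol centre forms racemic and is erased in step 9.

Step 7
Reactants: 11 tertiary propargylic alcohol
Product: 12 (E)-3-[4-(benzyloxy)benzyl]-6-[4-(benzyloxy)phenyl]-4-[2-(3-methoxyphenyl)ethyl]hex-4-en-1-yn-3-yl acetate (racemic)
Conditions: Ac2O, Et3N, DMAP, CH2Cl2, rt
Reagents that add atoms: acetic anhydride, CC(=O)OC(C)=O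
Why: DMAP-catalysed acyl transfer acetylates tertiary propargylic alcohols under basic conditions that cannot ionise the carbinol or disturb the alkene.

Step 8
Reactants: 12 terminal-alkyne acetate; 13 4-(benzyloxy)benzoyl chloride
Product: 14 (E)-4-[4-(benzyloxy)benzyl]-1,7-bis[4-(benzyloxy)phenyl]-5-[2-(3-methoxyphenyl)ethyl]-1-oxohept-5-en-2-yn-4-yl acetate (racemic)
Conditions: PdCl2(PPh3)2 (2 mol %), CuI (4 mol %), Et3N (1.5 equiv), THF, rt
Reagents that add atoms: none
Why: Acyl Sonogashira coupling, in which the aroylpalladium chloride from oxidative addition of 13 to zerovalent palladium is intercepted by the copper acetylide; the tertiary acetate has no propargylic hydrogen and should not ionise at room temperature.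

Step 9
Reactants: 14 ynone acetate (3-acetoxy-1,4-enyne); 15 carbon monoxide
Product: 18 2-[4-(benzyloxy)benzoyl]-4,6-bis[4-(benzyloxy)benzyl]-3-hydroxy-5-[2-(3-methoxyphenyl)ethyl]phenyl acetate, via dienylketene 16 (not isolated), via cyclohexadienone 17 (not isolated)
Conditions: [Rh(CO)2Cl]2 (5 mol %), CO (5 bar), ClCH2CH2Cl, 70 °C
Reagents that add atoms: none
Why: Proposed new method: [Rh(CO)2Cl]2 (monovalent rhodium) binds the ynone, the acetate carbonyl oxygen attacks the alkyne carbon β to the aroyl group (future C3) in a 5-exo sense, and cleavage of the old carbinol C–O bond gives a rhodium carbene at C4, conjugated with C3=C2 and C1=C6, which takes up CO to form the C4–C5 bond as dienylketene 16. The central ring is closed by 6π electrocyclisation of 16 (six-membered carbocycle, C5–C6 bond, equally reachable as reductive elimination from the rhodacycle), and enolisation of the C6 hydrogen of cyclohexadienone 17 gives phenol 18. The closest known reaction type is the rhodium-catalysed carbonylative [5+1] benzannulation of 3-acyloxy-1,4-enynes bearing terminal alkynes to resorcinol monoesters, together with the 1,2-acyloxy shift of propargyl esters whose alkyne carries an acceptor group; pairing an acyl-substituted internal alkyne with CO capture is the untested part. No stereocentre survives, since the racemic carbinol carbon of 14 becomes sp2 and the sp3 C6 of 17 is lost on tautomerisation. The step needs 1,2- rather than 1,3-acyloxy migration (the latter would lead through an allenyl acetate to [4+1] cyclopentenone products); the aroyl group secures this by making the alkyne carbon next to the carbinol the electrophilic Michael terminus, and the E alkene keeps the C6 benzyl group outside during ring closure.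

Step 10
Reactants: 18 resorcinol monoacetate (C3 acetate, C5 free OH)
Product: 19 2-[4-(benzyloxy)benzoyl]-4,6-bis[4-(benzyloxy)benzyl]-3-methoxy-5-[2-(3-methoxyphenyl)ethyl]phenyl acetate
Conditions: MeI, K2CO3, DMF (dry), rt
Reagents that add atoms: iodomethane, CI
Why: Williamson O-methylation of the only free phenol; the other resorcinol oxygen is masked as the hindered acetate, so the symmetric diol should be methylated once only.

Step 11
Reactants: 19 methyl ether acetate
Product: 20 2-{[4-(benzyloxy)phenyl](hydroxy)methyl}-4,6-bis[4-(benzyloxy)benzyl]-3-methoxy-5-[2-(3-methoxyphenyl)ethyl]phenol (racemic)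
Conditions: LiAlH4, THF, 0 °C to rt; Na2SO4·10H2O quench; crude product carried on
Reagents that add atoms: none
Why: Hydride reduction, in which LiAlH4 converts the diaryl ketone into the benzhydrol and cleaves the aryl acetate to the phenol while benzyl and methyl ethers are inert; the new carbinol centre is racemic and is removed in step 12.

Step 12
Reactants: 20 benzhydrol phenol
Product: 21 2,4,6-tris(4-hydroxybenzyl)-3-methoxy-5-[2-(3-methoxyphenyl)ethyl]phenol (CNP0285788.0)
Conditions: H2 (1 atm), 10% Pd/C, EtOAc–AcOH, rt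
Reagents that add atoms: none
Why: Catalytic hydrogenolysis cleaves the three aryl benzyl ethers and the electron-rich, doubly benzylic C–OH bond (activated by ortho-hydroxy and para-oxygen groups) in one operation, leaving the methyl ethers and arenes untouched.

**Compound list**

1 | diethyl {2-[methoxy(methyl)amino]-2-oxoethyl}phosphonate | CCOP(=O)(OCC)CC(=O)N(C)OC | starting material
2 | 1-(2-bromoethyl)-3-methoxybenzene | COc1cccc(CCBr)c1 | starting material
3 | diethyl {1-[methoxy(methyl)amino]-4-(3-methoxyphenyl)-1-oxobutan-2-yl}phosphonate (racemic) | CCOP(=O)(OCC)C(CCc1cccc(OC)c1)C(=O)N(C)OC | intermediate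
4 | 2-[4-(benzyloxy)phenyl]ethanol | OCCc1ccc(OCc2ccccc2)cc1 | starting material
5 | [4-(benzyloxy)phenyl]acetaldehyde | O=CCc1ccc(OCc2ccccc2)cc1 | intermediate
6 | (E)-4-[4-(benzyloxy)phenyl]-N-methoxy-2-[2-(3-methoxyphenyl)ethyl]-N-methylbut-2-enamide | CON(C)C(=O)/C(CCc1cccc(OC)c1)=C/Cc1ccc(OCc2ccccc2)cc1 | intermediate
7 | 4-(benzyloxy)benzyl chloride | ClCc1ccc(OCc2ccccc2)cc1 | starting material
8 | [4-(benzyloxy)benzyl]magnesium chloride | Cl[Mg]Cc1ccc(OCc2ccccc2)cc1 | intermediate
9 | (E)-1,5-bis[4-(benzyloxy)phenyl]-3-[2-(3-methoxyphenyl)ethyl]pent-3-en-2-one | O=C(Cc1ccc(OCc2ccccc2)cc1)/C(CCc1cccc(OC)c1)=C/Cc1ccc(OCc2ccccc2)cc1 | intermediate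
10 | ethynylmagnesium bromide | C#C[Mg]Br | starting material
11 | (E)-3-[4-(benzyloxy)benzyl]-6-[4-(benzyloxy)phenyl]-4-[2-(3-methoxyphenyl)ethyl]hex-4-en-1-yn-3-ol (racemic) | C#CC(O)(Cc1ccc(OCc2ccccc2)cc1)/C(CCc1cccc(OC)c1)=C/Cc1ccc(OCc2ccccc2)cc1 | intermediate
12 | (E)-3-[4-(benzyloxy)benzyl]-6-[4-(benzyloxy)phenyl]-4-[2-(3-methoxyphenyl)ethyl]hex-4-en-1-yn-3-yl acetate (racemic) | C#CC(OC(C)=O)(Cc1ccc(OCc2ccccc2)cc1)/C(CCc1cccc(OC)c1)=C/Cc1ccc(OCc2ccccc2)cc1 | intermediate
13 | 4-(benzyloxy)benzoyl chloride | O=C(Cl)c1ccc(OCc2ccccc2)cc1 | starting material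
14 | (E)-4-[4-(benzyloxy)benzyl]-1,7-bis[4-(benzyloxy)phenyl]-5-[2-(3-methoxyphenyl)ethyl]-1-oxohept-5-en-2-yn-4-yl acetate (racemic) | CC(=O)OC(C#CC(=O)c1ccc(OCc2ccccc2)cc1)(Cc1ccc(OCc2ccccc2)cc1)/C(CCc1cccc(OC)c1)=C/Cc1ccc(OCc2ccccc2)cc1 | intermediate
15 | carbon monoxide | [C-]#[O+] | starting material
16 | dienylketene (C4–C5 bond formed, acetate on C3; not isolated) | O=C=C(C(=O)c1ccc(OCc2ccccc2)cc1)/C(OC(C)=O)=C(Cc1ccc(OCc2ccccc2)cc1)\C(CCc1cccc(OC)c1)=C\Cc1ccc(OCc2ccccc2)cc1 | intermediate
17 | cyclohexa-2,4-dienone keto tautomer of 18 (racemic at C6; not isolated) | O=C1C(Cc2ccc(OCc3ccccc3)cc2)C(CCc2cccc(OC)c2)=C(Cc2ccc(OCc3ccccc3)cc2)C(OC(C)=O)=C1C(=O)c1ccc(OCc2ccccc2)cc1 | intermediate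
18 | 2-[4-(benzyloxy)benzoyl]-4,6-bis[4-(benzyloxy)benzyl]-3-hydroxy-5-[2-(3-methoxyphenyl)ethyl]phenyl acetate | COc1cccc(CCc2c(Cc3ccc(OCc4ccccc4)cc3)c(OC(C)=O)c(C(=O)c3ccc(OCc4ccccc4)cc3)c(O)c2Cc2ccc(OCc3ccccc3)cc2)c1 | intermediate
19 | 2-[4-(benzyloxy)benzoyl]-4,6-bis[4-(benzyloxy)benzyl]-3-methoxy-5-[2-(3-methoxyphenyl)ethyl]phenyl acetate | COc1cccc(CCc2c(Cc3ccc(OCc4ccccc4)cc3)c(OC(C)=O)c(C(=O)c3ccc(OCc4ccccc4)cc3)c(OC)c2Cc2ccc(OCc3ccccc3)cc2)c1 | intermediate
20 | 2-{[4-(benzyloxy)phenyl](hydroxy)methyl}-4,6-bis[4-(benzyloxy)benzyl]-3-methoxy-5-[2-(3-methoxyphenyl)ethyl]phenol (racemic) | COc1cccc(CCc2c(Cc3ccc(OCc4ccccc4)cc3)c(O)c(C(O)c3ccc(OCc4ccccc4)cc3)c(OC)c2Cc2ccc(OCc3ccccc3)cc2)c1 | intermediate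
21 | 2,4,6-tris(4-hydroxybenzyl)-3-methoxy-5-[2-(3-methoxyphenyl)ethyl]phenol | COc1cccc(CCc2c(Cc3ccc(O)cc3)c(O)c(Cc3ccc(O)cc3)c(OC)c2Cc2ccc(O)cc2)c1 | target

**Step count**

Total: 12 steps. Longest linear sequence: 10 steps (1, 3, 5, 6, 7, 8, 9, 10, 11, 12).

**Steps most likely to fail**

Step 9. The acetate may shift 1,3 instead of 1,2, giving an allenyl acetate and then [4+1] cyclopentenone products, or the acyl carbene may be diverted (Rautenstrauch-type five-ring closure, attack by the ketone oxygen) before CO is captured. The fallback uses the established terminal-alkyne form of the same benzannulation and installs the C4 carbon afterwards. It sets out from 12. With [Rh(CO)2Cl]2 and CO, 12 should give 2,4-bis[4-(benzyloxy)benzyl]-5-hydroxy-3-[2-(3-methoxyphenyl)ethyl]phenyl acetate F1, which has C4 unsubstituted. Methylation with MeI and K2CO3 gives 2,4-bis[4-(benzyloxy)benzyl]-5-methoxy-3-[2-(3-methoxyphenyl)ethyl]phenyl acetate F2. Methanolysis with K2CO3 in MeOH gives 2,4-bis[4-(benzyloxy)benzyl]-5-methoxy-3-[2-(3-methoxyphenyl)ethyl]phenol F3. Its bromomagnesium salt (EtMgBr, toluene–CH2Cl2, rt) is then hydroxyalkylated by 4-(benzyloxy)benzaldehyde (excess) at C4, the only free ortho position, through the magnesium chelate. This comes back to the route at 20.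

Step 6. The acetylide may deprotonate the benzyl ketone at its benzylic α-carbon instead of adding, with recovery of 9 and drift of the double bond out of conjugation. The fallback reverses the order of the two carbon nucleophiles so that the ketone attacked has no α-hydrogen. It sets out from 6. Commercial lithium (trimethylsilyl)acetylide in THF at −78 °C gives (E)-6-[4-(benzyloxy)phenyl]-4-[2-(3-methoxyphenyl)ethyl]-1-(trimethylsilyl)hex-4-en-1-yn-3-one F4. Grignard reagent 8 adds 1,2 to this silyl-shielded ynone at −78 °C to give (E)-3-[4-(benzyloxy)benzyl]-6-[4-(benzyloxy)phenyl]-4-[2-(3-methoxyphenyl)ethyl]-1-(trimethylsilyl)hex-4-en-1-yn-3-ol F5. Desilylation with K2CO3 in MeOH comes back to the route at 11.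

Step 3. The arylacetaldehyde may be enolised and self-condense, the E/Z ratio may erode, and base may move the new double bond into conjugation with the arene. The fallback makes the alkene with a robust aldehyde and forms the allyl–aryl bond by cross-coupling. It sets out from 3. Olefination with (tert-butyldimethylsilyloxy)acetaldehyde (NaH, THF) gives (E)-4-[(tert-butyldimethylsilyl)oxy]-N-methoxy-2-[2-(3-methoxyphenyl)ethyl]-N-methylbut-2-enamide F6. TBAF gives (E)-4-hydroxy-N-methoxy-2-[2-(3-methoxyphenyl)ethyl]-N-methylbut-2-enamide F7. An Appel reaction (CBr4, PPh3) gives (E)-4-bromo-N-methoxy-2-[2-(3-methoxyphenyl)ethyl]-N-methylbut-2-enamide F8. Suzuki–Miyaura coupling of this allylic bromide with 4-(benzyloxy)phenylboronic acid (Pd(PPh3)4, K2CO3, THF–H2O) joins the arene at the unsubstituted allyl terminus and comes back to the route at 6.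

**Further compounds**

F1 | step 9 | 2,4-bis[4-(benzyloxy)benzyl]-5-hydroxy-3-[2-(3-methoxyphenyl)ethyl]phenyl acetate | COc1cccc(CCc2c(Cc3ccc(OCc4ccccc4)cc3)c(OC(C)=O)cc(O)c2Cc2ccc(OCc3ccccc3)cc2)c1
F2 | step 9 | 2,4-bis[4-(benzyloxy)benzyl]-5-methoxy-3-[2-(3-methoxyphenyl)ethyl]phenyl acetate | COc1cccc(CCc2c(Cc3ccc(OCc4ccccc4)cc3)c(OC(C)=O)cc(OC)c2Cc2ccc(OCc3ccccc3)cc2)c1
F3 | step 9 | 2,4-bis[4-(benzyloxy)benzyl]-5-methoxy-3-[2-(3-methoxyphenyl)ethyl]phenol | COc1cccc(CCc2c(Cc3ccc(OCc4ccccc4)cc3)c(O)cc(OC)c2Cc2ccc(OCc3ccccc3)cc2)c1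
F4 | step 6 | (E)-6-[4-(benzyloxy)phenyl]-4-[2-(3-methoxyphenyl)ethyl]-1-(trimethylsilyl)hex-4-en-1-yn-3-one | C[Si](C)(C)C#CC(=O)/C(CCc1cccc(OC)c1)=C/Cc1ccc(OCc2ccccc2)cc1
F5 | step 6 | (E)-3-[4-(benzyloxy)benzyl]-6-[4-(benzyloxy)phenyl]-4-[2-(3-methoxyphenyl)ethyl]-1-(trimethylsilyl)hex-4-en-1-yn-3-ol (racemic) | C[Si](C)(C)C#CC(O)(Cc1ccc(OCc2ccccc2)cc1)/C(CCc1cccc(OC)c1)=C/Cc1ccc(OCc2ccccc2)cc1
F6 | step 3 | (E)-4-[(tert-butyldimethylsilyl)oxy]-N-methoxy-2-[2-(3-methoxyphenyl)ethyl]-N-methylbut-2-enamide | CON(C)C(=O)/C(CCc1cccc(OC)c1)=C/CO[Si](C)(C)C(C)(C)C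
F7 | step 3 | (E)-4-hydroxy-N-methoxy-2-[2-(3-methoxyphenyl)ethyl]-N-methylbut-2-enamide | CON(C)C(=O)/C(CCc1cccc(OC)c1)=C/CO
F8 | step 3 | (E)-4-bromo-N-methoxy-2-[2-(3-methoxyphenyl)ethyl]-N-methylbut-2-enamide | CON(C)C(=O)/C(CCc1cccc(OC)c1)=C/CBr
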